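The readings are calculated on assumed constants.

- If target can turn back into starting material, its growth stops at a fixed ratio of target to starting material, and the bending target columns of the earlier runs let me read that ratio.

| setting | noon | spring | green | red |
|---|---|---|---|---|
| starting material | 0.013 M | 0.066 M | 0.012 M | 0.050 M |
| catalyst | 70 µM | 70 µM | 70 µM | 70 µM |
| temperature | 75 °C | 88 °C | 95 °C | 80 °C |
| remark | run made earlier | run made earlier |  |  |
| time |  |  | 12 h | 12 h |

- noon (time / h: target / %, starting material / %): 1.00: 3.5, 95.1; 2.00: 6.8, 89.2; 3.00: 9.5, 84.9; 6.00: 17.9, 73.4; 12.0: 28.7, 57.2
- spring (time / h: target / %, starting material / %): 1.00: 5.8, 87.7; 3.00: 15.0, 70.1; 6.00: 24.6, 51.1; 8.00: 28.5, 41.8; 12.0: 33.0, 32.3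

(readings scatter by 0.5 percentage points)

- which one finishes higher in amount of target, in percent of the starting material charged ("neither" within 2 percentage points) (green / red / neither)
- amount of target at the end, in percent of the starting material charged, green
- amount of target at the end, in percent of the starting material charged, red

- in a conversion other conformer counts as not yet reacted

- The first hour of the spring run gives target a pseudo-first-order constant of 0.0618 h⁻¹, reckoned on the mean starting material of that hour.
- Over the last stretch of the spring run this constant allows a higher rate than the readings show. That shortfall gives 1.63 as the standstill ratio, the ratio of target to starting material at which target stops growing. It is a reading and carries the scatter of the readings.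
- I test it on the noon run, whose first hour gives 0.0359 h⁻¹. Its last stretch, with target divided by the ratio and subtracted from starting material, gives 0.0353 h⁻¹, about the same.
- Assuming the charge does not matter, I spread the constant logarithmically over temperature: 0.0442 h⁻¹ for red and 0.0828 h⁻¹ for green.
- The overall fall of starting material, spread the same way from the last readings and taken as exponential, gives a mean starting material of 70.9% in red and 48.9% in green.
- Constant times time times that mean is my first answer, and it ignores the way back. Putting each answer back as mean target over the ratio, and going round until the number stands, amounts to dividing by one plus weight times constant times time over the ratio. The weight is mean target over final target. A straight line has weight 0.5, which gives 37.3% for green and 32.4% for red.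
- The weak link is the pair of assumed shapes, so I reforge it from the readings. In the spring run the mean starting material taken from the readings is 0.938 of the exponential one and the weight is 0.655. In the noon run they are 0.985 and 0.569.
- Using the spring figures for green and the noon figures for red, I commit to 32.6% for green and 31.3% for red, a gap smaller than the margin, so my answer is neither.
- The forecast differs from my reckoning: it says green, with 40% for green and 28% for red, on the ground that “The dilute solution means little inhibition”.
- The flask gives 31.4% for green and 31.3% for red, so the answer is neither.

    starting material ⇌ other conformer (K = 1.10, k = 5.10 × 10⁻⁴ min⁻¹, Ea = 108 kJ mol⁻¹, ΔH = −4.00 kJ mol⁻¹)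
    catalyst + other conformer → catalyst + isomer of the product (k = 16.0 L mol⁻¹ min⁻¹, Ea = 51.0 kJ mol⁻¹)
    starting material + catalyst ⇌ catalyst + target (K = 1.70, k = 11.0 L mol⁻¹ min⁻¹, Ea = 45.0 kJ mol⁻¹, ΔH = 0 kJ mol⁻¹)
    catalyst + target → catalyst + over-reaction product (k = 0.370 L mol⁻¹ min⁻¹, Ea = 60.0 kJ mol⁻¹)
    (constants at 80 °C)

- The standstill ratio times the starting material left gives 37.1% in green and 76.1% in red, and target stands below both. The neighbour is red with 2.8 × 10⁻⁴ M of catalyst, which holds 30.0% starting material at the end. The ratio times that amount gives 48.9%, and the neighbour holds 50.6% target.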